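The whole eremophilane skeleton of the target is disconnected back to acyclic farnesyl diphosphate. Fungal aristolochene synthase folds this diphosphate and, in one operation, forms the C6–C7 and C5–C10 bonds of rings A and B, moves hydride and methyl to create the cis C4/C5 dimethyl pair, fixes C7, and leaves the C9=C10 alkene. The step exploits the fact that C4, C5 and C7 of the target match (+)-aristolochene and that its alkene sits where the C9 oxygen, the C8 oxygen and the C10 hydrogen are needed. The precursor is simply (2E,6E)-farnesyl diphosphate, made from farnesol in two steps.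

Key step: step 3

Remarks on the chemistry
- Numbering and faces: eremophilane numbering is used (ring A = C1–C5, C10; ring B = C5–C10; C15 on C4, C14 on C5, isopropenyl C11–C13 on C7). β is the face of the C5 methyl group. The target is then 3α,9α-diacyloxy-8α-hydroxy-4β,5β-dimethyl-7α-isopropenyl-10αH, i.e. (3R,4R,5R,7S,8R,9S,10R), a trans-decalin with the 8-OH axial and all other ring substituents except C14 equatorial.
- Structure check: the SMILES of aristolochene used here encodes (4S,5R,7S); C4, C5 and C7 of the target have the same spatial arrangement (the CIP letter at C4 changes only because C3 carries oxygen).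
- Assumption: the fungal synthase delivers this (4S,5R,7S) enantiomer, the dextrorotatory one; rotation and chiral GC of 5 are to be checked before material is carried on.

Step 1
Reactants: 1 (2E,6E)-farnesol
Product: 2 (2E,6E)-farnesyl chloride
Conditions: NCS, Me2S, CH2Cl2, −30 to 0 °C
Reagents that add atoms: N-chlorosuccinimide, O=C1CCC(=O)N1Cl
Why: Corey–Kim-type chlorination: the alkoxysulfonium salt formed from the allylic alcohol is displaced by chloride at the primary carbon, so the chloride should form without allylic transposition or loss of the 2E geometry; no stereocenter is created.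

Step 2
Reactants: 2 (2E,6E)-farnesyl chloride
Product: 3 (2E,6E)-farnesyl diphosphate (handled as its trisammonium salt)
Conditions: (Bu4N)3HP2O7, MeCN, rt; then Dowex 50W-X8 (NH4+ form), aq. NH4HCO3/i-PrOH; cellulose chromatography
Reagents that add atoms: tris(tetrabutylammonium) hydrogen diphosphate, CCCC[N+](CCCC)(CCCC)CCCC.CCCC[N+](CCCC)(CCCC)CCCC.CCCC[N+](CCCC)(CCCC)CCCC.OP(=O)([O-])OP(=O)([O-])[O-]
Why: SN2 displacement of the primary allylic chloride by the diphosphate anion in a dipolar aprotic solvent, the standard way to prenyl diphosphates, followed by cation exchange to the water-soluble ammonium salt that the enzyme accepts; no stereocenter is created.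

Step 3
Reactants: 3 (2E,6E)-farnesyl diphosphate
Product: 5 (+)-aristolochene, via (S)-germacrene A 4 (not isolated)
Conditions: recombinant fungal aristolochene synthase (Aspergillus terreus enzyme, His-tagged, from E. coli), MgCl2 (5 mM), Tris-HCl pH 7.5, glycerol, 30 °C, pentane overlay, 3 fed in portions
Reagents that add atoms: none
Why: Mg2+-assisted ionisation of the diphosphate gives the farnesyl cation, which is captured at C6 by the distal C7=C11 alkene (exo-mode macrocyclisation that closes the ten-membered ring through the C6–C7 bond) and loses a C12 proton to enzyme-bound germacrene A 4. Reprotonation at C1 then drives transannular attack of the C4=C5 alkene on C10 (6-endo with respect to ring A, dividing the macrocycle into rings A and B through the C5–C10 bond) to a eudesmane-type C4 cation. A 1,2-hydride shift from C5 to C4 and a 1,2-methyl shift from C10 to C5, each suprafacial and mutually antiperiplanar, followed by loss of H9, give the C9=C10 alkene. This is the native reaction of a class 1 (ionisation-initiated, Mg2+-dependent) sesquiterpene cyclase, so the closest known reaction type is the reaction itself. C7 is fixed by the face of the distal alkene that the active-site fold presents to C6, C4 by the face on which hydride arrives, and C5 by methyl entering the face opposite the departing hydride, which makes the two methyl groups cis. The step needs one folding mode out of many and termination at H9 instead of H1 or capture by water; both are secured by the enzyme template acting on its natural substrate, whose only demand is the (2E,6E) geometry of 3.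

Step 4
Reactants: 5 (+)-aristolochene
Product: 6 (4S,5R,7S)-eremophila-9,11-dien-8-one
Conditions: Rh2(caprolactamate)4 (1 mol %), t-BuOOH (70% aq., 5 equiv), K2CO3, CH2Cl2, rt
Reagents that add atoms: tert-butyl hydroperoxide, CC(C)(C)OO
Why: Radical allylic oxidation with t-BuOO•: abstraction of H8 gives the more substituted allyl radical (C8–C9–C10) and oxygen is taken up at its secondary end C8, the same site preference that turns 5-ene steroids into 7-ketones and valencene into nootkatone with an isopropenyl group left intact; no stereocenter is created and C7 keeps its equatorial isopropenyl group.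

Step 5
Reactants: 6 (4S,5R,7S)-eremophila-9,11-dien-8-one
Product: 8 8-(trimethylsilyloxy)-10αH-eremophila-8,11-diene, via lithium enolate 7 (not isolated)
Conditions: Li (2.2 equiv), t-BuOH (1.0 equiv), NH3(l)/THF, −78 °C; isoprene; NH3 removed; then TMSCl, Et3N, THF, −78 to 0 °C
Reagents that add atoms: chlorotrimethylsilane, C[Si](C)(C)Cl
Why: Dissolving-metal (Birch-type) conjugate reduction with trapping of the enolate: the C10 carbanion is protonated axially from the α face, anti to the axial C5 methyl group, which should give the trans-decalin (10αH), and the enolate, formed only towards C9, is fixed as its silyl ether while the isolated isopropenyl alkene is not reduced.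

Step 6
Reactants: 8 8-(trimethylsilyloxy)-10αH-eremophila-8,11-diene
Product: 11 9α-hydroxy-10αH-eremophil-11-en-8-one, via silyloxy epoxide 9 (not isolated), via 9α-silyloxy ketone 10 (not isolated)
Conditions: mCPBA (1.05 equiv), NaHCO3, CH2Cl2, −20 °C; then 1 M HCl, THF, 0 °C
Reagents that add atoms: 3-chloroperoxybenzoic acid, O=C(OO)c1cccc(Cl)c1
Why: Rubottom oxidation: the peracid attacks the electron-rich silyl enol ether, far faster than the isopropenyl alkene, from the α face because the β face of C9 is syn-axial to the C5 methyl group, and silyl migration followed by acid cleavage should give the equatorial 9α-alcohol.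

Step 7
Reactants: 11 9α-hydroxy-10αH-eremophil-11-en-8-one
Product: 12 10αH-eremophil-11-ene-8α,9α-diol
Conditions: LiBH(s-Bu)3 (2.5 equiv), THF, −78 °C; then NaOH, H2O2, 0 °C
Reagents that add atoms: none
Why: Diastereoselective ketone reduction with a bulky trialkylborohydride: hydride arrives along the equatorial direction, away from the axial α-hydrogens at C6 and C10, so the new C8 alcohol should be axial (8α) and cis to the 9α-hydroxyl.

Step 8
Reactants: 12 10αH-eremophil-11-ene-8α,9α-diol
Product: 13 10αH-eremophil-11-ene-3α,8α,9α-triol
Conditions: CYP102A1 (P450 BM3) variant (E. coli lysate), NADP+ (cat.), D-glucose, glucose dehydrogenase, air, KPi pH 8.0, 2% DMSO, 25 °C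
Reagents that add atoms: dioxygen, O=O
Why: Proposed new method: no enzyme is yet known to hydroxylate C3 of this diol, so a CYP102A1 variant has to be found by screening a mutant panel and sharpened by directed evolution; the reasoning is that the haem ferryl-oxo radical cation (tetravalent iron) abstracts a hydrogen atom and returns OH to the same face (radical rebound, retention), that anchoring the polar C8/C9 diol end at the mouth of the pocket presents the distal methylenes of ring A to the haem, and that at C3 the equatorial α-hydrogen is the exposed one (the β-hydrogen is syn-axial to the C5 methyl group), which leads to the equatorial 3α-alcohol of the target; the closest known reaction type is the C3 hydroxylation of trans-decalin terpenoids of the sclareolide and sclareol type to their equatorial 3-alcohols by engineered P450 BM3 variants, in the latter case with a vinyl group left untouched.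

Step 9
Reactants: 13 10αH-eremophil-11-ene-3α,8α,9α-triol; 14 hex-2-ynoic acid
Product: 15 3α,9α-bis(hex-2-ynoyloxy)-10αH-eremophil-11-en-8α-ol
Conditions: 14 (2.3 equiv), DCC (2.4 equiv), DMAP (0.1 equiv), CH2Cl2, −20 to 0 °C
Reagents that add atoms: none
Why: Steglich esterification under kinetic control: the two equatorial hydroxyls at C3 and C9 should be acylated while the axial 8α-hydroxyl, flanked by the C7 isopropenyl group and the new C9 ester and syn-axial to H6α and H10α, stays free; no stereocenter is touched.

Step 10
Reactants: 15 3α,9α-bis(hex-2-ynoyloxy)-10αH-eremophil-11-en-8α-ol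
Product: 16 3α,9α-bis[(Z)-hex-2-enoyloxy]-10αH-eremophil-11-en-8α-ol (CNP0420276.1)
Conditions: H2 (1 atm), Pd/CaCO3 poisoned with Pb(OAc)2 (Lindlar catalyst), quinoline, EtOAc, rt, stopped after 2 equiv H2
Reagents that add atoms: none
Why: Lindlar semihydrogenation: syn delivery of hydrogen on the poisoned palladium surface should turn both conjugated alkynes into Z-enoates, and the unactivated 1,1-disubstituted isopropenyl alkene is not expected to be reduced before hydrogen uptake is stopped.

Compound list
1 | (2E,6E)-farnesol | CC(C)=CCC/C(C)=C/CC/C(C)=C/CO | starting material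
2 | (2E,6E)-farnesyl chloride | CC(C)=CCC/C(C)=C/CC/C(C)=C/CCl | intermediate
3 | (2E,6E)-farnesyl diphosphate (used as trisammonium salt) | CC(C)=CCC/C(C)=C/CC/C(C)=C/COP(=O)(O)OP(=O)(O)O | intermediate
4 | (S)-germacrene A, (1(10)E,4E,7S)-germacra-1(10),4,11-triene (enzyme-bound, not isolated) | C=C(C)[C@@H]1C/C=C(C)/CC/C=C(C)/CC1 | intermediate
5 | (+)-aristolochene, (4S,5R,7S)-eremophila-9,11-diene | C=C(C)[C@@H]1C[C@]2(C)[C@@H](C)CCCC2=CC1 | intermediate
6 | (4S,5R,7S)-eremophila-9,11-dien-8-one | C=C(C)[C@@H]1C[C@]2(C)[C@@H](C)CCCC2=CC1=O | intermediate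
7 | lithium 10αH-eremophila-8,11-dien-8-olate (not isolated) | C=C(C)[C@@H]1C[C@]2(C)[C@@H](C)CCC[C@H]2C=C1[O-].[Li+] | intermediate
8 | 8-(trimethylsilyloxy)-10αH-eremophila-8,11-diene | C=C(C)[C@@H]1C[C@]2(C)[C@@H](C)CCC[C@H]2C=C1O[Si](C)(C)C | intermediate
9 | 8α,9α-epoxy-8β-(trimethylsilyloxy)-10αH-eremophil-11-ene (not isolated) | C=C(C)[C@@H]1C[C@]2(C)[C@@H](C)CCC[C@H]2[C@@H]3O[C@]13O[Si](C)(C)C | intermediate
10 | 9α-(trimethylsilyloxy)-10αH-eremophil-11-en-8-one (not isolated) | C=C(C)[C@@H]1C[C@]2(C)[C@@H](C)CCC[C@H]2[C@H](O[Si](C)(C)C)C1=O | intermediate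
11 | 9α-hydroxy-10αH-eremophil-11-en-8-one | C=C(C)[C@@H]1C[C@]2(C)[C@@H](C)CCC[C@H]2[C@H](O)C1=O | intermediate
12 | 10αH-eremophil-11-ene-8α,9α-diol | C=C(C)[C@@H]1C[C@]2(C)[C@@H](C)CCC[C@H]2[C@H](O)[C@@H]1O | intermediate
13 | 10αH-eremophil-11-ene-3α,8α,9α-triol | C=C(C)[C@@H]1C[C@]2(C)[C@@H](C)[C@H](O)CC[C@H]2[C@H](O)[C@@H]1O | intermediate
14 | hex-2-ynoic acid | CCCC#CC(=O)O | starting material
15 | 3α,9α-bis(hex-2-ynoyloxy)-10αH-eremophil-11-en-8α-ol | C=C(C)[C@@H]1C[C@]2(C)[C@@H](C)[C@H](OC(=O)C#CCCC)CC[C@H]2[C@H](OC(=O)C#CCCC)[C@@H]1O | intermediate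
16 | 3α,9α-bis[(Z)-hex-2-enoyloxy]-10αH-eremophil-11-en-8α-ol, (3R,4R,5R,7S,8R,9S,10R), CNP0420276.1 | C=C(C)[C@@H]1C[C@]2(C)[C@@H](C)[C@H](OC(=O)/C=C\CCC)CC[C@H]2[C@H](OC(=O)/C=C\CCC)[C@@H]1O | target

Total step count: 10
Longest linear sequence: 10 steps (1 to 16); hex-2-ynoic acid 14 enters at step 9.

Steps most likely to fail

Step 8 (enzymatic C3 hydroxylation). What may go wrong is insufficient site selectivity of the oxygen transfer (to C2, C1 or the isopropenyl group instead of C3) or poor turnover with a non-natural substrate. The fallback uses known chemistry only, sets out from enone 6 and comes back at triol 13; it relays the enone oxygen pattern through ring A to C3 before ring B is elaborated.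
- Dehydrogenation of 6 with chloranil (t-BuOH, reflux) should give the linear dienone (4S,5R,7S)-eremophila-1,9,11-trien-8-one F1.
- Isopropenyl acetate with TsOH should convert it into the linear trienyl acetate 8-acetoxyeremophila-1(10),2,8,11-tetraene F2.
- The homoannular C10=C1–C2=C3 diene of F2 should add singlet oxygen (O2, tetraphenylporphyrin, hν, CH2Cl2, 0 °C) in a [4+2] sense on the α face, away from both methyl groups, to give the endoperoxide 8-acetoxy-3α,10α-epidioxyeremophila-1,8,11-triene F3.
- Diimide (KO2CN=NCO2K, AcOH, MeOH) should saturate only the strained C1=C2 bond to give 8-acetoxy-3α,10α-epidioxyeremophila-8,11-diene F4.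
- Zn in AcOH should cleave the O–O bond to 8-acetoxyeremophila-8,11-diene-3α,10α-diol F5.
- K2CO3 in MeOH at 0 °C should remove the enol acetate and expel the tertiary 10-hydroxyl, which is β to the liberated ketone, to give 3α-hydroxyeremophila-9,11-dien-8-one F6.
- F6 then passes through the same three operations as the main line: Li/NH3 followed by TMSCl/Et3N to 3α,8-bis(trimethylsilyloxy)-10αH-eremophila-8,11-diene F7, Rubottom oxidation (mCPBA, then dilute HCl) to 3α,9α-dihydroxy-10αH-eremophil-11-en-8-one F8, and LiBH(s-Bu)3 reduction to 13.

Step 9 (selective bis-acylation). What may go wrong is loss of site selectivity in the acylation (acylation of the axial O8, or migration of the acyl group from O9 to O8) and base-induced isomerisation of the ynoate. The fallback sets out from triol 13 and comes back at 15; it replaces kinetic discrimination by tin-directed acylation. Heating 13 with Bu2SnO (toluene, reflux, water removed) should give the stannylene acetal 8α,9α-O-(dibutylstannylene)-10αH-eremophil-11-ene-3α,8α,9α-triol F9. Treatment of F9 at 0 °C with hex-2-ynoic anhydride F10 (2.2 equiv, made beforehand from 14 with half an equivalent of DCC) and catalytic DMAP should deliver one acyl group to the tin-activated equatorial O9 and one to O3 in the ordinary way, while O8 stays bound to tin until aqueous work-up releases 15.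

Step 4 (allylic oxidation). What may go wrong is hydrogen abstraction at the wrong allylic site (C1, C7 or C12) and over-oxidation of the enone. The fallback sets out from 5 and comes back at 6; it replaces radical oxidation by a Schenck ene reaction and an oxidative allylic transposition. Singlet oxygen (O2, tetraphenylporphyrin, hν, CH2Cl2, 0 °C) should attack the trisubstituted C9=C10 alkene on the α face and take H8 from the disubstituted side of the alkene, as 5-ene steroids do, giving 10α-hydroperoxyeremophila-8,11-diene F11. PPh3 added to the same flask should reduce it to eremophila-8,11-dien-10α-ol F12. Pyridinium chlorochromate ([C5H5NH][CrO3Cl]) in CH2Cl2 should then move the oxygen from C10 to C8 through the allylic chromate ester (Babler–Dauben oxidative transposition) and give 6.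

Further compounds
F1 | step 8 | (4S,5R,7S)-eremophila-1,9,11-trien-8-one | C=C(C)[C@@H]1C[C@]2(C)[C@@H](C)CC=CC2=CC1=O
F2 | step 8 | 8-acetoxyeremophila-1(10),2,8,11-tetraene | C=C(C)[C@@H]1C[C@]2(C)[C@@H](C)C=CC=C2C=C1OC(C)=O
F3 | step 8 | 8-acetoxy-3α,10α-epidioxyeremophila-1,8,11-triene | C=C(C)[C@@H]1C[C@]2(C)[C@@H](C)[C@H]3C=C[C@@]2(OO3)C=C1OC(C)=O
F4 | step 8 | 8-acetoxy-3α,10α-epidioxyeremophila-8,11-diene | C=C(C)[C@@H]1C[C@]2(C)[C@@H](C)[C@H]3CC[C@@]2(OO3)C=C1OC(C)=O
F5 | step 8 | 8-acetoxyeremophila-8,11-diene-3α,10α-diol | C=C(C)[C@@H]1C[C@]2(C)[C@@H](C)[C@H](O)CC[C@@]2(O)C=C1OC(C)=O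
F6 | step 8 | 3α-hydroxyeremophila-9,11-dien-8-one | C=C(C)[C@@H]1C[C@]2(C)[C@@H](C)[C@H](O)CCC2=CC1=O
F7 | step 8 | 3α,8-bis(trimethylsilyloxy)-10αH-eremophila-8,11-diene | C=C(C)[C@@H]1C[C@]2(C)[C@@H](C)[C@H](O[Si](C)(C)C)CC[C@H]2C=C1O[Si](C)(C)C
F8 | step 8 | 3α,9α-dihydroxy-10αH-eremophil-11-en-8-one | C=C(C)[C@@H]1C[C@]2(C)[C@@H](C)[C@H](O)CC[C@H]2[C@H](O)C1=O
F9 | step 9 | 8α,9α-O-(dibutylstannylene)-10αH-eremophil-11-ene-3α,8α,9α-triol | C=C(C)[C@@H]1C[C@]2(C)[C@@H](C)[C@H](O)CC[C@H]2[C@H](O[Sn]3(CCCC)CCCC)[C@@H]1O3
F10 | step 9 | hex-2-ynoic anhydride | CCCC#CC(=O)OC(=O)C#CCCC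
F11 | step 4 | 10α-hydroperoxyeremophila-8,11-diene | C=C(C)[C@@H]1C[C@]2(C)[C@@H](C)CCC[C@@]2(OO)C=C1
F12 | step 4 | eremophila-8,11-dien-10α-ol | C=C(C)[C@@H]1C[C@]2(C)[C@@H](C)CCC[C@@]2(O)C=C1
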